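**Plan**
Locants (elemane numbering): the ring is C5–C10. C10 bears CH3 (C14) and the vinyl group (C1=C2), C5 the 3-hydroxyprop-1-en-2-yl arm (C4, C3, C15), C6 the OH, C7 the acrylic acid arm (C11, C12, C13), C8 the ester oxygen, and C9 is the ring CH2. β is the ring face that carries the vinyl group.
Enabling feature: vinyl carbon C1 and the oxygen on C6 stand cis-1,3 (diaxial) on the cyclohexane. They can be tied back into a γ-butyrolactone ring C1(=O)–O–C6–C5–C10 whose α-carbon is the quaternary C10. The 2-substituted acrylate on C7 is the footprint of a radical allyl transfer (SH2′).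
Retrosynthesis: cut the C8–O acyl bond, then C1=C2 (Wittig, back to the bridging lactone), then C9–C10 and C7–C8 together. This releases a two-carbon silyl enol ether and a monocyclic lactone with PhSe on C10 and an allyl sulfone enoate on C6. Both ring bonds join carbons of like polarity (donor–donor, acceptor–acceptor), so radicals make them.
Forward: the lactone ring is present from the first compound. The cyclohexane ring arises in one step across lactone atoms C10 and C6, the lactone is then opened to vinyl and OH, and the side-chain acid is joined last.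
Stereochemistry: C6 comes from (S)-5-(hydroxymethyl)furan-2(5H)-one and C5 from anti cuprate addition. C10, C8 and C7 are set in the annulation under control of the lactone. The Z alkene of the side chain comes from the ring of 3-methylfuran-2(5H)-one.

Key step: step 9

Assumption: the target is a γ-hydroxy acid whose C6 hydroxyl is cis to the C7 acrylic acid arm. It is taken to be isolable in the open form if it is liberated as the carboxylate and acidified only to about pH 5 in the cold.

Step 1
Reactants: 1 (S)-5-(hydroxymethyl)furan-2(5H)-one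
Product: 2 (S)-5-[(tert-butyldimethylsilyloxy)methyl]furan-2(5H)-one
Conditions: TBSCl, imidazole, CH2Cl2, 0 °C to rt
Reagents that add atoms: tert-butyldimethylsilyl chloride, CC(C)(C)[Si](C)(C)Cl
Why: Imidazole-promoted silylation of a primary alcohol, which touches no stereocentre and supplies the bulky C6 substituent that will steer the conjugate addition.

Step 2
Reactants: 3 2-bromoprop-2-en-1-ol
Product: 4 [(2-bromoprop-2-en-1-yl)oxy](tert-butyl)diphenylsilane
Conditions: TBDPSCl, imidazole, CH2Cl2, rt
Reagents that add atoms: tert-butyldiphenylsilyl chloride, CC(C)(C)[Si](Cl)(c1ccccc1)c1ccccc1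
Why: Standard silylation that gives a C15 protecting group which outlasts the TBS and Me3Si ethers and whose bulk retards O-to-C silyl migration in the derived vinyllithium.

Step 3
Reactants: 4 [(2-bromoprop-2-en-1-yl)oxy](tert-butyl)diphenylsilane; 2 (S)-5-[(tert-butyldimethylsilyloxy)methyl]furan-2(5H)-one
Product: 8 (3S,4R,5S)-5-[(tert-butyldimethylsilyloxy)methyl]-4-[3-(tert-butyldiphenylsilyloxy)prop-1-en-2-yl]-3-methyloxolan-2-one, via vinyllithium 5 (not isolated), via lithium divinylcuprate 6 (not isolated), via lithium enolate 7 (not isolated)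
Conditions: 4 (2.2 equiv), t-BuLi (4.4 equiv), Et2O, −78 °C; CuBr·SMe2 (1.1 equiv), −78 to −40 °C; 2, −78 °C; then MeI, DMPU, −78 to −20 °C; aq. NH4Cl
Reagents that add atoms: iodomethane, CI
Why: Tandem cuprate 1,4-addition and enolate alkylation on a butenolide, in which the cuprate adds anti to the C6 CH2OTBS group and so sets C5, while MeI enters anti to the new C5 arm at a centre (C10) that is erased later.

Step 4
Reactants: 8 (3S,4R,5S)-α-methyl lactone
Product: 10 (3S,4R,5S)-5-[(tert-butyldimethylsilyloxy)methyl]-4-[3-(tert-butyldiphenylsilyloxy)prop-1-en-2-yl]-3-methyl-3-(phenylselanyl)oxolan-2-one, via lithium enolate 9 (not isolated)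
Conditions: LiN(i-Pr)2 (LDA), THF, −78 °C; PhSeBr, −78 °C
Reagents that add atoms: benzeneselenenyl bromide, Br[Se]c1ccccc1
Why: α-Selenenylation of a lactone enolate (selenium enters anti to the C5 arm, of no consequence) gives a tertiary selenide that tolerates the amine bases and nucleophiles of steps 6–8, where a tertiary bromide would eliminate, and serves as the radical precursor.

Step 5
Reactants: 10 selenide
Product: 11 primary alcohol (C7 OH free; otherwise as 10)
Conditions: camphorsulfonic acid (10 mol %), MeOH/CH2Cl2, 0 °C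
Reagents that add atoms: none
Why: Acid-catalysed methanolysis cleaves the primary TBS ether much faster than the TBDPS ether and leaves lactone and selenide alone.

Step 6
Reactants: 11 primary alcohol
Product: 12 aldehyde (C7 = CHO on lactone carbon C6)
Conditions: (COCl)2, DMSO, CH2Cl2, −78 °C; Et3N, −78 to −20 °C
Reagents that add atoms: none
Why: Swern oxidation uses activated DMSO at low temperature and spares the selenide (peroxide or hypervalent iodine oxidants would start a selenoxide elimination), and any enolisation at C6 returns to the favoured trans C5/C6 arrangement.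

Step 7
Reactants: 12 aldehyde; 13 tert-butyl acrylate
Product: 14 allylic alcohol C7H(OH)–C11(=C13H2)CO2t-Bu (both C7 epimers)
Conditions: 13 (5 equiv), quinuclidine (0.5 equiv), MeOH (1 equiv), rt
Reagents that add atoms: none
Why: Morita–Baylis–Hillman reaction of an activated α-acyloxy aldehyde forms C7–C11, and the new carbinol centre needs no control because step 8 removes it.

Step 8
Reactants: 14 allylic alcohol
Product: 16 (Z)-allyl sulfone C6–C7H=C11(CO2t-Bu)–C13H2SO2Ph (C6 cis to CH2SO2Ph), via allylic acetate 15 (not isolated)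
Conditions: Ac2O, pyridine, DMAP (cat.), CH2Cl2, 0 °C; concentrate; PhSO2Na, DMF, rt
Reagents that add atoms: acetic anhydride, CC(=O)OC(C)=O (atoms stay only in 15); sodium benzenesulfinate, [Na+].[O-]S(=O)c1ccccc1
Why: SN2′ displacement of a Morita–Baylis–Hillman acetate by sulfinate at the CH2 terminus is the known route to (Z)-2-(sulfonylmethyl)enoates and places the radical leaving group on C13 and the acceptor carbon at C7.

Step 9
Reactants: 16 (Z)-allyl sulfone selenide; 17 trimethyl(vinyloxy)silane
Product: 18 bridged lactone tert-butyl 2-{1-methyl-7-oxo-3-(trimethylsilyloxy)-8-[3-(tert-butyldiphenylsilyloxy)prop-1-en-2-yl]-6-oxabicyclo[3.2.1]octan-4-yl}acrylate (10α-CH3; β C1(=O)–O6 bridge; 5β arm; 7β arm; 8α-OSiMe3)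
Conditions: 17 (15 equiv), Bu3SnSnBu3 (1.2 equiv), benzene (0.02 M in 16), sunlamp through Pyrex, 25–35 °C
Reagents that add atoms: none
Why: Proposed new method: Bu3Sn• from photolysis of the ditin abstracts PhSe from 16 to give the planar, electrophilic tertiary α-lactone radical at C10, which adds to the CH2 terminus of the electron-rich enol ether 17 (C9–C10); the nucleophilic α-silyloxy radical at C8 then attacks C7 of the electron-poor enoate (C7–C8), and the C11 radical expels PhSO2•, which unveils the C11=C13 acrylate and is turned back into Bu3Sn• by the ditin. Each elementary step is known (addition of α-ester radicals to enol ethers and vinyl esters, radical annulation by addition–cyclisation, Keck-type allyl transfer from allyl sulfones under ditin), but their union into a [4+2] annulation that bridges a γ-lactone is not, hence the label. The cyclohexane ring closes 6-exo-trig, whereas 4-exo or 5-endo closure of the first radical onto its own enoate is barred by geometry and by polarity mismatch, which leaves it time for the bimolecular step. C10 is set by approach of 17 anti to the adjacent C5 arm, that is on the lactone face that carries C7, and an adduct from the other face cannot reach C7 and cannot enter the product. C8 and C7 are set in a chair-like transition state of the forming 6-oxabicyclo[3.2.1]octane, where OSiMe3 avoids the axial site under the lactone bridge and the bulky C11 arm avoids the axial site syn to H5 and H9, so that both should end equatorial and trans. The step needs the C8 radical to prefer the enoate over the C3=C4 alkene, over more 17 and over PhSe transfer, which is secured by polarity matching, by the trans ring fusion that closure onto C3=C4 would demand, by high dilution of 16 and by only a moderate excess of 17.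

Step 10
Reactants: 18 bridged lactone
Product: 19 bridged lactol (C1 = CHOH; both anomers)
Conditions: i-Bu2AlH (1.1 equiv), toluene, −78 °C; aq. potassium sodium tartrate
Reagents that add atoms: none
Why: Partial reduction of a lactone to the lactol, in which the lactone (locked in the more reactive E ester conformation) is attacked ahead of the conjugated, α-branched tert-butyl ester and the aluminium hemiacetal is stable at −78 °C.

Step 11
Reactants: 19 bridged lactol
Product: 21 diol tert-butyl ester (10β-vinyl; 6β-OH; 8α-OH; C15 OTBDPS), via trimethylsilyl ether 20 (not isolated)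
Conditions: Ph3PCH3Br, n-BuLi, THF, 0 °C; 19, 0 °C to rt; work-up; citric acid, MeOH, 0 °C
Reagents that add atoms: methyltriphenylphosphonium bromide, C[P+](c1ccccc1)(c1ccccc1)c1ccccc1.[Br-]
Why: Wittig methylenation of the lactol through its open hydroxy aldehyde form turns C1 into the vinyl CH and releases O6 as the axial hydroxyl without touching a stereocentre, while the lithium counter-ion, low temperature and bulk of the tert-butyl ester hold back attack of the C6 alkoxide on C12, and mild acid methanolysis then removes only the Me3Si ether.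

Step 12
Reactants: 22 3-methylfuran-2(5H)-one
Product: 25 4-methoxybenzyl (Z)-4-acetoxy-2-methylbut-2-enoate, via potassium carboxylate 23 (not isolated), via hydroxy ester 24 (not isolated)
Conditions: KOH (1.0 equiv), MeOH/H2O, rt; evaporate to dryness; 4-methoxybenzyl chloride, Bu4NI (cat.), DMF, rt; then Ac2O, pyridine, DMAP (cat.), 0 °C
Reagents that add atoms: potassium hydroxide, [K+].[OH-]; 4-methoxybenzyl chloride, COc1ccc(CCl)cc1; acetic anhydride, CC(=O)OC(C)=O
Why: Saponification of the butenolide delivers the Z geometry because carbonyl and CH2O are cis in the ring, and O-alkylation of the dry carboxylate followed at once by acetylation locks the open form without ever activating the acid toward relactonisation.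

Step 13
Reactants: 25 4-methoxybenzyl ester
Product: 26 (Z)-4-acetoxy-2-methylbut-2-enoic acid
Conditions: CF3CO2H, anisole, CH2Cl2, 0 °C
Reagents that add atoms: none
Why: Acidolysis of the 4-methoxybenzyl ester, with Friedel–Crafts capture of the benzyl cation by anisole, frees the acid without base, so the acetate and the Z alkene stay intact.

Step 14
Reactants: 26 (Z)-4-acetoxy-2-methylbut-2-enoic acid; 21 diol tert-butyl ester
Product: 28 C8 ester (8α-O-[(Z)-4-acetoxy-2-methylbut-2-enoyl]; 6β-OH free), via mixed anhydride 27 (not isolated)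
Conditions: 26, 2,4,6-trichlorobenzoyl chloride, Et3N, toluene, rt; then 21, DMAP (0.3 equiv), toluene, 0 °C to rt
Reagents that add atoms: 2,4,6-trichlorobenzoyl chloride, O=C(Cl)c1c(Cl)cc(Cl)cc1Cl (atoms stay only in 27)
Why: Yamaguchi esterification should pick the equatorial C8 hydroxyl because the C6 hydroxyl is axial, flanked by two branched arms and syn-diaxial to the vinyl group, and the mixed anhydride with little DMAP at low temperature is the protocol known to preserve angelate-type Z geometry.

Step 15
Reactants: 28 C8 ester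
Product: 30 target, via bis(trimethylsilyl) derivative 29 (not isolated)
Conditions: Me3SiOTf, 2,6-lutidine, CH2Cl2, 0 °C; concentrate; Bu4NF/AcOH (1:1), THF, 0 °C to rt; pH 5 phosphate buffer, 0 °C
Reagents that add atoms: trimethylsilyl trifluoromethanesulfonate, C[Si](C)(C)OS(=O)(=O)C(F)(F)F (atoms stay only in 29)
Why: Silyl triflate-mediated cleavage of the tert-butyl ester (loss of isobutene) followed by buffered fluoride desilylation, in which the silyl ester falls first so that C12 is an unreactive carboxylate before O6 and O15 are freed, and the acetate buffer spares the two remaining esters.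

**Compound list**
1 | (S)-5-(hydroxymethyl)furan-2(5H)-one | O=C1O[C@H](CO)C=C1 | starting material
2 | (S)-5-[(tert-butyldimethylsilyloxy)methyl]furan-2(5H)-one | O=C1O[C@H](CO[Si](C)(C)C(C)(C)C)C=C1 | intermediate
3 | 2-bromoprop-2-en-1-ol | C=C(Br)CO | starting material
4 | [(2-bromoprop-2-en-1-yl)oxy](tert-butyl)diphenylsilane | C=C(Br)CO[Si](c1ccccc1)(c1ccccc1)C(C)(C)C | intermediate
5 | 3-(tert-butyldiphenylsilyloxy)prop-1-en-2-yllithium | [Li]C(=C)CO[Si](c1ccccc1)(c1ccccc1)C(C)(C)C | intermediate
6 | lithium bis[3-(tert-butyldiphenylsilyloxy)prop-1-en-2-yl]cuprate | [Li+].C=C(CO[Si](c1ccccc1)(c1ccccc1)C(C)(C)C)[Cu-]C(=C)CO[Si](c1ccccc1)(c1ccccc1)C(C)(C)C | intermediate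
7 | lithium enolate of the 1,4-adduct (C5 arm trans to C7) | [Li]OC1=C[C@H](C(=C)CO[Si](c2ccccc2)(c2ccccc2)C(C)(C)C)[C@@H](CO[Si](C)(C)C(C)(C)C)O1 | intermediate
8 | (3S,4R,5S)-5-[(tert-butyldimethylsilyloxy)methyl]-4-[3-(tert-butyldiphenylsilyloxy)prop-1-en-2-yl]-3-methyloxolan-2-one | O=C1O[C@H](CO[Si](C)(C)C(C)(C)C)[C@@H](C(=C)CO[Si](c2ccccc2)(c2ccccc2)C(C)(C)C)[C@@H]1C | intermediate
9 | lithium enolate of 8 | [Li]OC1=C(C)[C@H](C(=C)CO[Si](c2ccccc2)(c2ccccc2)C(C)(C)C)[C@@H](CO[Si](C)(C)C(C)(C)C)O1 | intermediate
10 | (3S,4R,5S)-3-methyl-3-(phenylselanyl) lactone (Se trans to the C5 arm) | O=C1O[C@H](CO[Si](C)(C)C(C)(C)C)[C@@H](C(=C)CO[Si](c2ccccc2)(c2ccccc2)C(C)(C)C)[C@]1(C)[Se]c3ccccc3 | intermediate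
11 | primary alcohol (C7 OH) | O=C1O[C@H](CO)[C@@H](C(=C)CO[Si](c2ccccc2)(c2ccccc2)C(C)(C)C)[C@]1(C)[Se]c3ccccc3 | intermediate
12 | aldehyde (C7 CHO) | O=C1O[C@H](C=O)[C@@H](C(=C)CO[Si](c2ccccc2)(c2ccccc2)C(C)(C)C)[C@]1(C)[Se]c3ccccc3 | intermediate
13 | tert-butyl acrylate | C=CC(=O)OC(C)(C)C | starting material
14 | Morita–Baylis–Hillman alcohol (both C7 epimers) | O=C1O[C@H](C(O)C(=C)C(=O)OC(C)(C)C)[C@@H](C(=C)CO[Si](c2ccccc2)(c2ccccc2)C(C)(C)C)[C@]1(C)[Se]c3ccccc3 | intermediate
15 | Morita–Baylis–Hillman acetate (both C7 epimers) | O=C1O[C@H](C(OC(C)=O)C(=C)C(=O)OC(C)(C)C)[C@@H](C(=C)CO[Si](c2ccccc2)(c2ccccc2)C(C)(C)C)[C@]1(C)[Se]c3ccccc3 | intermediate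
16 | (Z)-allyl sulfone selenide | O=C1O[C@H](/C=C(/C(=O)OC(C)(C)C)CS(=O)(=O)c4ccccc4)[C@@H](C(=C)CO[Si](c2ccccc2)(c2ccccc2)C(C)(C)C)[C@]1(C)[Se]c3ccccc3 | intermediate
17 | trimethyl(vinyloxy)silane | C=CO[Si](C)(C)C | starting material
18 | bridged lactone (6-oxabicyclo[3.2.1]octan-7-one; 8α-OSiMe3, 7β acrylate arm, 5β arm, 10α-CH3) | O=C2[C@@]1(C)C[C@H](O[Si](C)(C)C)[C@@H](C(=C)C(=O)OC(C)(C)C)[C@@H](O2)[C@H]1C(=C)CO[Si](c3ccccc3)(c3ccccc3)C(C)(C)C | intermediate
19 | bridged lactol (both anomers at C1) | OC2[C@@]1(C)C[C@H](O[Si](C)(C)C)[C@@H](C(=C)C(=O)OC(C)(C)C)[C@@H](O2)[C@H]1C(=C)CO[Si](c3ccccc3)(c3ccccc3)C(C)(C)C | intermediate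
20 | 10β-vinyl 6β-alcohol, C8 trimethylsilyl ether | C=C[C@@]1(C)C[C@H](O[Si](C)(C)C)[C@@H](C(=C)C(=O)OC(C)(C)C)[C@@H](O)[C@H]1C(=C)CO[Si](c2ccccc2)(c2ccccc2)C(C)(C)C | intermediate
21 | 6β,8α-diol tert-butyl ester | C=C[C@@]1(C)C[C@H](O)[C@@H](C(=C)C(=O)OC(C)(C)C)[C@@H](O)[C@H]1C(=C)CO[Si](c2ccccc2)(c2ccccc2)C(C)(C)C | intermediate
22 | 3-methylfuran-2(5H)-one | CC1=CCOC1=O | starting material
23 | potassium (Z)-4-hydroxy-2-methylbut-2-enoate | [K+].[O-]C(=O)/C(C)=C\CO | intermediate
24 | 4-methoxybenzyl (Z)-4-hydroxy-2-methylbut-2-enoate | COc1ccc(COC(=O)/C(C)=C\CO)cc1 | intermediate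
25 | 4-methoxybenzyl (Z)-4-acetoxy-2-methylbut-2-enoate | COc1ccc(COC(=O)/C(C)=C\COC(C)=O)cc1 | intermediate
26 | (Z)-4-acetoxy-2-methylbut-2-enoic acid | OC(=O)/C(C)=C\COC(C)=O | intermediate
27 | (Z)-4-acetoxy-2-methylbut-2-enoic 2,4,6-trichlorobenzoic anhydride | O=C(OC(=O)/C(C)=C\COC(C)=O)c1c(Cl)cc(Cl)cc1Cl | intermediate
28 | C8 ester, tert-butyl ester, C15 TBDPS ether, 6β-OH free | C=C[C@@]1(C)C[C@H](OC(=O)/C(C)=C\COC(C)=O)[C@@H](C(=C)C(=O)OC(C)(C)C)[C@@H](O)[C@H]1C(=C)CO[Si](c2ccccc2)(c2ccccc2)C(C)(C)C | intermediate
29 | trimethylsilyl ester and C6 trimethylsilyl ether of the C15 TBDPS ether | C=C[C@@]1(C)C[C@H](OC(=O)/C(C)=C\COC(C)=O)[C@@H](C(=C)C(=O)O[Si](C)(C)C)[C@@H](O[Si](C)(C)C)[C@H]1C(=C)CO[Si](c2ccccc2)(c2ccccc2)C(C)(C)C | intermediate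
30 | CNP0261293.7 (10β-vinyl, 10α-CH3, 5β arm, 6β-OH, 7β acrylic acid arm, 8α-acyloxy) | C=C[C@@]1(C)C[C@H](OC(=O)/C(C)=C\COC(C)=O)[C@@H](C(=C)C(=O)O)[C@@H](O)[C@H]1C(=C)CO | target

**Total step count:** 15. **Longest linear sequence:** 12 steps (1, 3–11, 14, 15).

**Steps most likely to fail**

Step 9 (bears the label).
- What may go wrong: telomerisation of the enol ether; selenium transfer to the C8 radical before ring closure; capture of the C8 radical by the C3=C4 alkene; slow regeneration of the tin radical from the sulfonyl radical.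

Step 11.
- What may go wrong: attack of the C6 alkoxide on the tert-butyl ester (translactonisation) while the ylide is still consuming the aldehyde; reluctance of the bridged lactol to open.
- Fallback (from 19 back to 21):
  - Me3SiCH2MgCl (3 equiv, THF, −20 °C) adds to the open form and gives the β-hydroxysilane F1, in which O6 is held as a poorly nucleophilic magnesium alkoxide at low temperature.
  - BF3·OEt2 (CH2Cl2, −20 °C) then triggers the acidic Peterson elimination to the vinyl group.
  - Citric acid in MeOH strips the C8 silyl ether to give 21.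

Step 14.
- What may go wrong: Z to E isomerisation of the activated acid by reversible conjugate addition of DMAP; sluggish acylation next to the C7 arm; erosion of site selectivity under forcing.
- Fallback (from 21 back to 28):
  - The ester bond is made first with an acid that has no alkene geometry to lose. DCC with catalytic DMAP couples 2-[bis(2,2,2-trifluoroethoxy)phosphoryl]propanoic acid to the C8 hydroxyl and gives the phosphonate ester F2.
  - KN(SiMe3)2 (1.0 equiv, which deprotonates only the far more acidic phosphonate carbon), 18-crown-6, THF, −78 °C and 2-oxoethyl acetate then build the Z alkene on the substrate by Still–Gennari olefination to give 28.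

**Further compounds**
F1 | step 11 | β-hydroxysilane (both C1 epimers) | C[Si](C)(C)CC(O)[C@@]1(C)C[C@H](O[Si](C)(C)C)[C@@H](C(=C)C(=O)OC(C)(C)C)[C@@H](O)[C@H]1C(=C)CO[Si](c2ccccc2)(c2ccccc2)C(C)(C)C
F2 | step 14 | C8 2-[bis(2,2,2-trifluoroethoxy)phosphoryl]propanoate (both epimers at the phosphonate carbon) | C=C[C@@]1(C)C[C@H](OC(=O)C(C)P(=O)(OCC(F)(F)F)OCC(F)(F)F)[C@@H](C(=C)C(=O)OC(C)(C)C)[C@@H](O)[C@H]1C(=C)CO[Si](c2ccccc2)(c2ccccc2)C(C)(C)C
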